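**Plan**

1. Retrosynthesis (target numbering O1, C2, C3, C3a, C4, C5, C6, C7, C7a): the palmitate is cut at the C6–O acyl bond, the butenolide at O1–C7a (with C3=C3a traced back to a C3a hydroxyl), and the carbocycle at C5–C6 and C6–C7.
2. Enabling feature: C6 is the only oxygenated carbon of the six-membered ring and lies between CH2-5 and CH2-7, each bound to a fully substituted carbon (C4, C7a). C6 can therefore come from carbon monoxide, and C5–C4–C3a–C7a–C7 from an isopropenylcyclopropane (three-membered ring C3a–C4–C5, alkene C7a=C7).
3. Forward order: the gem-dimethylcyclopropane is made first by isopropylidene transfer to α-methylene-γ-butyrolactone, and the lactone is then unfolded into the isopropenyl group and a tert-butyl acetate arm. The cyclohexenone ring arises by [5+1] carbonylation, and the γ-lactone ring closes last, followed by acylation and dehydration.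
4. Stereochemistry: C6 comes from an enantioselective enzymatic reduction of the achiral ketone. C7a is relayed from C6 by hydroxyl-directed syn epoxidation and anti opening of the epoxide by the ester carbonyl.

Key step: step 6

Assumption: ring atoms of all intermediates are referred to by the target's benzofuranone numbers, and a ketoreductase with the required facial preference for ketone 13 is taken to be identifiable by routine panel screening.

**Route**

Step 1
Reactants: 1 α-methylene-γ-butyrolactone; 2 isopropyltriphenylphosphonium iodide
Product: 4 (±)-1,1-dimethyl-5-oxaspiro[2.4]heptan-4-one, via isopropylidenetriphenylphosphorane 3 (not isolated)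
Conditions: 2 (1.2 equiv), n-BuLi (1.15 equiv), THF, 0 °C; then 1 added slowly at −78 °C, warm to rt, then 50 °C
Reagents that add atoms: none
Why: Michael-initiated ring closure, in which the non-stabilised ylide adds to the unhindered exocyclic methylene and the lactone enolate then expels triphenylphosphine from the fully substituted phosphonium carbon in a 3-exo-tet closure (ylide gem-dimethylcyclopropanation of an α,β-unsaturated ester); the spiro stereocentre forms racemic and is erased in step 6.

Step 2
Reactants: 4 (±)-1,1-dimethyl-5-oxaspiro[2.4]heptan-4-one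
Product: 5 (±)-1-[1-(2-hydroxyethyl)-2,2-dimethylcyclopropyl]ethan-1-one
Conditions: MeLi (1.05 equiv), THF, −78 → −40 °C; aq NH4Cl at low temperature
Reagents that add atoms: methyllithium, [Li]C
Why: Single addition of an organolithium to a γ-lactone, which should stop after one equivalent because the tetrahedral adduct does not collapse before the cold quench and the lactone has no α-hydrogen to lose.

Step 3
Reactants: 5 (±)-1-[1-(2-hydroxyethyl)-2,2-dimethylcyclopropyl]ethan-1-one; 6 methyltriphenylphosphonium bromide
Product: 8 (±)-2-[2,2-dimethyl-1-(prop-1-en-2-yl)cyclopropyl]ethan-1-ol, via methylenetriphenylphosphorane 7 (not isolated)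
Conditions: 6 (3 equiv), KOtBu (3 equiv), THF, 0 °C → reflux
Reagents that add atoms: none
Why: Wittig methylenation of a hindered methyl ketone with excess ylide, one equivalent being spent on the free hydroxyl, which leaves the cyclopropane untouched.

Step 4
Reactants: 8 (±)-2-[2,2-dimethyl-1-(prop-1-en-2-yl)cyclopropyl]ethan-1-ol
Product: 10 (±)-2-[2,2-dimethyl-1-(prop-1-en-2-yl)cyclopropyl]acetic acid, via cyclopropylacetaldehyde 9 (not isolated)
Conditions: TEMPO (20 mol%), PhI(OAc)2 (2.2 equiv), MeCN/H2O 1:1, rt
Reagents that add atoms: water, O
Why: Nitroxyl-catalysed oxidation with a hypervalent iodine co-oxidant takes the primary alcohol through the aldehyde hydrate to the acid under nearly neutral conditions that spare the acid-sensitive isopropenylcyclopropane.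

Step 5
Reactants: 10 (±)-2-[2,2-dimethyl-1-(prop-1-en-2-yl)cyclopropyl]acetic acid
Product: 11 (±)-tert-butyl 2-[2,2-dimethyl-1-(prop-1-en-2-yl)cyclopropyl]acetate
Conditions: O-tert-butyl-N,N'-diisopropylisourea (2 equiv), CH2Cl2, rt
Reagents that add atoms: O-tert-butyl-N,N'-diisopropylisourea, CC(C)N=C(NC(C)C)OC(C)(C)C
Why: O-Alkylation of the carboxylic acid by the isourea proceeds without added acid or base, and the tert-butyl ester is chosen because it can later give up isobutene when its carbonyl opens the epoxide, so no basic hydrolysis of an epoxy ester is needed.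

Step 6
Reactants: 11 (±)-tert-butyl 2-[2,2-dimethyl-1-(prop-1-en-2-yl)cyclopropyl]acetate; 12 carbon monoxide
Product: 13 tert-butyl 2-(2,6,6-trimethyl-4-oxocyclohex-1-en-1-yl)acetate
Conditions: [Rh(CO)2Cl]2 (2.5 mol%), dppp (5 mol%), AgOTf (6 mol%), CO (0.2 atm in N2), 4 Å MS, 1,2-dichloroethane, 80 °C
Reagents that add atoms: none
Why: Monovalent rhodium binds the isopropenyl group and inserts into the adjacent C3a–C5 cyclopropane bond with release of ring strain, giving an allyl–alkyl rhodacycle (η3 over C3a–C7a–C7, σ at C5); CO then inserts into the Rh–C5 bond and reductive elimination at the unsubstituted allyl terminus C7 frees the β,γ-unsaturated ketone. The closest known reaction type is the transition-metal-catalysed carbonylative [5+1] cycloaddition of vinylcyclopropanes to cyclohexenones. The six-membered carbocycle closes as a [5+1] annulation, that is by acyl–allyl reductive elimination forming C6–C7 after C5–C6 was formed by migratory insertion; coupling at the other allyl terminus C3a is excluded because it would give a cyclobutanone. No stereocentre is formed and the cyclopropane stereocentre of racemic 11 is erased, so 13 is achiral. The step needs cleavage of the C3a–CH2 bond and not the C3a–CMe2 bond, which the preference for a primary over a tertiary alkyl–rhodium bond secures, and it needs the metallacycle to survive until CO is taken up, which is helped by the Rh–CH2–CMe2 unit having no β-hydrogen. The tetrasubstituted C3a=C7a alkene must stay out of conjugation with the ketone, which the neutral aprotic medium and the immediate use of crude 13 in step 7 secure.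

Step 7
Reactants: 13 tert-butyl 2-(2,6,6-trimethyl-4-oxocyclohex-1-en-1-yl)acetate
Product: 14 tert-butyl 2-[(4R)-4-hydroxy-2,6,6-trimethylcyclohex-1-en-1-yl]acetate
Conditions: ketoreductase (NADPH-dependent, (R)-selective hit of a commercial panel), NADP+ (cat.), i-PrOH (10% v/v), KH2PO4/K2HPO4 buffer pH 7, 30 °C
Reagents that add atoms: none
Why: Enzymatic hydride transfer to one face of the prochiral ketone sets C6, the enzyme pocket telling the flat CH2–C(Me)= flank from the bulky CH2–CMe2 flank as in known enzymatic reductions of 2,2,6-trimethylcyclohexane-1,4-dione, while the neutral buffer leaves the β,γ-alkene in place; (4R) here is the same spatial arrangement as (6S) in the target, the descriptor differing only because the ranks of the two CH2 flanks swap.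

Step 8
Reactants: 14 tert-butyl 2-[(4R)-4-hydroxy-2,6,6-trimethylcyclohex-1-en-1-yl]acetate
Product: 15 tert-butyl 2-[(1R,4S,6S)-4-hydroxy-2,2,6-trimethyl-7-oxabicyclo[4.1.0]heptan-1-yl]acetate (epoxide oxygen cis to the hydroxyl)
Conditions: VO(acac)2 (5 mol%), t-BuOOH (1.5 equiv, decane), CH2Cl2, 0 °C → rt
Reagents that add atoms: tert-butyl hydroperoxide, CC(C)(C)OO
Why: Hydroxyl-directed vanadium-catalysed epoxidation of a homoallylic cyclohexenol, in which the vanadium alkoxide of the C6 hydroxyl delivers the peroxide oxygen to the same face of the electron-rich tetrasubstituted alkene, so that C3a and C7a are set syn to C6–OH.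

Step 9
Reactants: 15 tert-butyl 2-[(1R,4S,6S)-4-hydroxy-2,2,6-trimethyl-7-oxabicyclo[4.1.0]heptan-1-yl]acetate
Product: 16 (3aR,6S,7aR)-3a,6-dihydroxy-4,4,7a-trimethylhexahydro-1-benzofuran-2(3H)-one
Conditions: TFA (5 equiv), CH2Cl2, 0 °C → rt; aq NaHCO3
Reagents that add atoms: none
Why: Acid-promoted epoxide opening with neighbouring-group participation, in which the ester carbonyl oxygen attacks the tertiary C7a from the face opposite the protonated epoxide oxygen (inversion at C7a, cis-fused five-membered ring) and the tert-butyl group leaves as isobutene, placing the lactone oxygen anti to C6–OH and leaving the C3a hydroxyl syn; any butenolide formed early by loss of water would simply be acylated to the target in step 10.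

Step 10
Reactants: 16 (3aR,6S,7aR)-3a,6-dihydroxy-4,4,7a-trimethylhexahydro-1-benzofuran-2(3H)-one; 17 palmitoyl chloride
Product: 18 (3aR,6S,7aR)-3a-hydroxy-4,4,7a-trimethyl-2-oxooctahydro-1-benzofuran-6-yl hexadecanoate
Conditions: 17 (1.1 equiv), pyridine, DMAP (10 mol%), CH2Cl2, 0 °C → rt
Reagents that add atoms: none
Why: DMAP-catalysed acylation with an acid chloride is selective for the unhindered secondary C6 hydroxyl over the tertiary C3a hydroxyl flanked by two fully substituted carbons, and the ester also protects C6 during the dehydration.

Step 11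
Reactants: 18 (3aR,6S,7aR)-3a-hydroxy-4,4,7a-trimethyl-2-oxooctahydro-1-benzofuran-6-yl hexadecanoate
Product: 20 (−)-3-O-palmitoylloliolide, via tertiary chlorosulfite 19 (not isolated)
Conditions: SOCl2 (3 equiv), pyridine, 0 °C → rt
Reagents that add atoms: none
Why: Dehydration of a tertiary β-hydroxy lactone by thionyl chloride and pyridine (activation of the C3a hydroxyl, then base-induced β-elimination), in which C3 carries the only β-hydrogens so the C3=C3a butenolide is the sole possible alkene and C6 and C7a are not touched.

**Compound list**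

1 | α-methylene-γ-butyrolactone (3-methylideneoxolan-2-one) | C=C1CCOC1=O | starting material
2 | isopropyltriphenylphosphonium iodide | CC(C)[P+](c1ccccc1)(c1ccccc1)c1ccccc1.[I-] | starting material
3 | isopropylidenetriphenylphosphorane (not isolated) | CC(C)=P(c1ccccc1)(c1ccccc1)c1ccccc1 | intermediate
4 | (±)-1,1-dimethyl-5-oxaspiro[2.4]heptan-4-one | CC1(C)CC12CCOC2=O | intermediate
5 | (±)-1-[1-(2-hydroxyethyl)-2,2-dimethylcyclopropyl]ethan-1-one | CC(=O)C1(CCO)CC1(C)C | intermediate
6 | methyltriphenylphosphonium bromide | C[P+](c1ccccc1)(c1ccccc1)c1ccccc1.[Br-] | starting material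
7 | methylenetriphenylphosphorane (not isolated) | C=P(c1ccccc1)(c1ccccc1)c1ccccc1 | intermediate
8 | (±)-2-[2,2-dimethyl-1-(prop-1-en-2-yl)cyclopropyl]ethan-1-ol | CC(=C)C1(CCO)CC1(C)C | intermediate
9 | (±)-2-[2,2-dimethyl-1-(prop-1-en-2-yl)cyclopropyl]acetaldehyde (not isolated) | CC(=C)C1(CC=O)CC1(C)C | intermediate
10 | (±)-2-[2,2-dimethyl-1-(prop-1-en-2-yl)cyclopropyl]acetic acid | CC(=C)C1(CC(=O)O)CC1(C)C | intermediate
11 | (±)-tert-butyl 2-[2,2-dimethyl-1-(prop-1-en-2-yl)cyclopropyl]acetate | CC(=C)C1(CC(=O)OC(C)(C)C)CC1(C)C | intermediate
12 | carbon monoxide | [C-]#[O+] | starting material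
13 | tert-butyl 2-(2,6,6-trimethyl-4-oxocyclohex-1-en-1-yl)acetate | CC1=C(CC(=O)OC(C)(C)C)C(C)(C)CC(=O)C1 | intermediate
14 | tert-butyl 2-[(4R)-4-hydroxy-2,6,6-trimethylcyclohex-1-en-1-yl]acetate | O[C@H]1CC(C)(C)C(CC(=O)OC(C)(C)C)=C(C)C1 | intermediate
15 | tert-butyl 2-[(1R,4S,6S)-4-hydroxy-2,2,6-trimethyl-7-oxabicyclo[4.1.0]heptan-1-yl]acetate | O[C@H]1CC(C)(C)[C@@]2(CC(=O)OC(C)(C)C)O[C@@]2(C)C1 | intermediate
16 | (3aR,6S,7aR)-3a,6-dihydroxy-4,4,7a-trimethylhexahydro-1-benzofuran-2(3H)-one | O[C@H]1CC(C)(C)[C@]2(O)CC(=O)O[C@]2(C)C1 | intermediate
17 | palmitoyl chloride | CCCCCCCCCCCCCCCC(=O)Cl | starting material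
18 | (3aR,6S,7aR)-3a-hydroxy-4,4,7a-trimethyl-2-oxooctahydro-1-benzofuran-6-yl hexadecanoate | CCCCCCCCCCCCCCCC(=O)O[C@H]1CC(C)(C)[C@]2(O)CC(=O)O[C@]2(C)C1 | intermediate
19 | (3aR,6S,7aR)-3a-[(chlorosulfinyl)oxy]-4,4,7a-trimethyl-2-oxooctahydro-1-benzofuran-6-yl hexadecanoate (not isolated) | CCCCCCCCCCCCCCCC(=O)O[C@H]1CC(C)(C)[C@]2(OS(=O)Cl)CC(=O)O[C@]2(C)C1 | intermediate
20 | (−)-3-O-palmitoylloliolide, (6S,7aR)-4,4,7a-trimethyl-2-oxo-2,4,5,6,7,7a-hexahydro-1-benzofuran-6-yl hexadecanoate | CCCCCCCCCCCCCCCC(=O)O[C@H]1CC(C)(C)C2=CC(=O)O[C@]2(C)C1 | target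

**Step count and risks**

Total step count: 11. Longest linear sequence: 11 steps (from 1 to 20).

Steps most likely to fail:

1. Step 6. Insertion of rhodium into the fully substituted cyclopropane may be too slow, or the rhodacycle may collapse by alkyl–allyl reductive elimination (vinylcyclopropane–cyclopentene rearrangement) before CO is taken up. In that case the same two bonds are made stoichiometrically with zerovalent iron in two separate stages, setting out from 11. Irradiation with Fe(CO)5 (hν, benzene, rt) should give the ring-opened and already carbonylated tricarbonyliron acyl(π-allyl) complex F1, which is isolated. Heating F1 under CO (5 atm, benzene, 70 °C) should then force acyl–allyl reductive elimination and return to the route at 13.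

2. Step 7. The two flanks of the carbonyl differ only beyond the adjacent CH2 groups, so facial discrimination by the enzyme may be insufficient, or the alkene may drift into conjugation during a slow bioreduction. Stereocontrol is then moved from reduction to resolution, setting out from 13. Reduction with NaBH4 (MeOH, 0 °C) gives the racemic alcohol F2. Immobilised Candida antarctica lipase B with vinyl acetate (MTBE, 30 °C) is expected, by the empirical size rule for lipase acylation of secondary alcohols with the CMe2 flank as the large group, to acylate the (R)-enantiomer to the (R)-acetate F3 and to leave the (S)-alcohol F4. After chromatographic separation, methanolysis of F3 (K2CO3, MeOH, rt) returns to the route at 14.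

3. Step 1. The enolate formed by conjugate addition may attack further acceptor (anionic oligomerisation) faster than it expels triphenylphosphine from a tertiary carbon. The cyclopropane is then built without an anionic intermediate, setting out from 1. 1,3-Dipolar cycloaddition of 2-diazopropane (ethereal solution made beforehand from acetone hydrazone and HgO, −78 → 0 °C) should give the spiro-1-pyrazoline F5. Photolysis (hν above 300 nm, ether, rt) then extrudes nitrogen and closes the three-membered ring, returning to the route at 4.

Further compounds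
F1 | step 6 | tricarbonyliron acyl(π-allyl) complex from 11 and CO (iron bound to the C6 acyl carbon and η3 to C3a–C7a–C7; drawn in its σ-allyl form) | O=C1CC(C)(C)C(CC(=O)OC(C)(C)C)=C(C)C[Fe]1(=C=O)(=C=O)=C=O
F2 | step 7 | (±)-tert-butyl 2-(4-hydroxy-2,6,6-trimethylcyclohex-1-en-1-yl)acetate | OC1CC(C)(C)C(CC(=O)OC(C)(C)C)=C(C)C1
F3 | step 7 | tert-butyl 2-[(4R)-4-acetoxy-2,6,6-trimethylcyclohex-1-en-1-yl]acetate | CC(=O)O[C@H]1CC(C)(C)C(CC(=O)OC(C)(C)C)=C(C)C1
F4 | step 7 | tert-butyl 2-[(4S)-4-hydroxy-2,6,6-trimethylcyclohex-1-en-1-yl]acetate | O[C@@H]1CC(C)(C)C(CC(=O)OC(C)(C)C)=C(C)C1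
F5 | step 1 | (±)-8,8-dimethyl-2-oxa-6,7-diazaspiro[4.4]non-6-en-1-one | O=C1OCCC12CC(C)(C)N=N2
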